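# Proposed synthesis of bis-coumarin 21 by a late twofold propargyl Claisen / oxa-electrocyclisation

## The problem

Target 21 joins two 7-methoxycoumarin units through their C8 atoms to a 1,4-dimethylcyclohex-3-ene, one bonded directly to ring carbon C2 and the other through an (E)-ethenyl bridge to the quaternary carbon C1. The two stereocentres are adjacent (C1 R, C2 R), and the C2 aryl group is cis to the C1 ethenyl arm. Neither centre can be corrected later, because C1 has no hydrogen and the C2 hydrogen is not acidic; they must be set together in one bond-forming event, or C1 must direct C2. Each arene carries its carbon substituent between two oxygen atoms, so every bond to C8 is doubly ortho-hindered. The coumarin lactones are opened by hydroxide, alkoxides, hydrides and organometallic reagents, so they should appear last. The electron-rich styrene and the trisubstituted ring alkene do not tolerate strong protic acid (a neighbouring free phenol would add across the ring alkene) or unselective oxidants. The feature that enables the key step is that in each coumarin O1 sits on C8a, next to the substituted C8, and the only free ortho carbon of that oxygen is C4a, which carries C4. The atoms O1, C2, C3 and C4 of both pyranones therefore map onto propargyl ethers of a bis-phenol in which each phenol has a single open ortho position.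

## Retrosynthesis

**21 to 20.** The two lactone carbonyls are removed, giving bis(2H-chromene) 20. No skeletal bond is cut. The allyl aryl ether stage tolerates the heat of the ring-forming step and keeps the base-labile lactones out of all earlier chemistry. The forward reaction must oxidise two O–CH2 groups that are allylic and α to oxygen without touching the carbocycle's allylic positions or the styrene.

**20 to 16.** On each arene the C4–C4a and O1–C2 bonds are cut, giving bis(propargyl ether) 16. This is preferred over condensation-type coumarin syntheses, which need a formyl group ortho to each phenol or strong acid. Here the only preparation is O-alkylation, and both heterocycles form in one operation. The precursor has no heterocycle and two identical side chains. The forward reaction needs the [3,3] shift to go to the single free ortho carbon of each ring and the cascade to end at the chromene.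

**16 to 14 and 15.** Two O–CH2 bonds are cut, giving bis-phenol 14 and two equivalents of propargyl bromide 15. The terminal alkynes enter only after all organometallic steps are finished.

**14 to 12, then to 7 and 9.** The phenols are masked as methoxymethyl ethers (12). The bond between the ethenyl bridge and its arene is then cut, giving (E)-alkenyl iodide 7 and arene 9, the methoxymethyl ether of 3-methoxyphenol 8. This cut is preferred over a benzylic ylide olefination of aldehyde 6 (E/Z mixtures at a hindered neopentyl aldehyde) because the alkene geometry is fixed in 7 before the coupling. The aryl nucleophile (aryllithium 10, then arylzinc 11) comes from 9 by metalation at the carbon between the two oxygen substituents. The forward reaction is a cross-coupling of a di-ortho-substituted arylzinc with retention of alkene geometry.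

**7 to 6.** The iodoalkene is taken back to aldehyde 6 by removing one carbon. The forward reaction is an E-selective iodo-olefination of an α-quaternary aldehyde.

**6 to 4 and 5.** Ring bonds C1–C2 and C5–C6 are cut (Diels–Alder), giving aryl diene 4 and methacrolein 5. This removes the ring and both stereocentres together, and it avoids forming the hindered aryl–C2 bond, because the arene arrives on the diene. Conjugate addition to a 4,4-disubstituted cyclohexenone is the weaker neighbour: a di-ortho-substituted aryl metal would have to choose a face between a methyl group and a slim unsaturated group. Dimerisation of 4 itself offers no handle for a chiral catalyst. The forward reaction must deliver "ortho" regiochemistry, endo orientation of the formyl group and one enal face.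

**4 to 2 and 3; 2 to 1.** The diene is cut at its C1=C2 bond into aldehyde 2 and allylic phosphonate 3. Aldehyde 2 is the methoxymethyl ether of 2-hydroxy-6-methoxybenzaldehyde 1, which already carries the 1,2,3-substitution pattern. Buying this pattern is preferred over formylating 9, which would add a cryogenic organolithium step to reach the same compound. Both arenes carry the same protecting group, so one operation later frees both phenols.

## Roads not taken

Alternative 1: The cyclohexene is cut at C1–C2 and C5–C6 as in the chosen route, but the ring-bound arene is delivered inside the dienophile. Methyl 5-methoxy-2-oxo-2H-chromene-3-carboxylate A1 would add (E)-trimethyl(2-methylbuta-1,3-dien-1-yl)silane A2 under a chiral Lewis acid to give cis-fused adduct A3.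
- Merits: the lactone ring forces the aryl carbon and the lactone carbonyl (the future ethenyl carbon) to be cis. The relative configuration is then enforced by the ring and does not depend on an endo preference, which is better than step 3 of the chosen plan. The silyl group directs regiochemistry and later allows protodesilylation with allyl shift to place the ring alkene.
- Weak points: the C3=C4 bond of a coumarin is a trisubstituted, sluggish dienophile, and the pairing puts the silyl-bearing terminus on the hindered benzylic carbon. Enantioselective catalysis has little precedent for this dienophile class. In A3 the quaternary carbon carries two carbonyl groups at the acid oxidation level: the ester must be reduced fully to a methyl group and the lactone carbonyl converted into the ethenyl arm. Both pyranones still have to be built afterwards.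
- Comparison: the chosen plan uses dienophile 5, which brings the quaternary carbon at its final oxidation levels (CH3 and CHO), and a single late step that makes both heterocycles. The step count after A3 would be clearly higher.

Alternative 2: The aryl–carbonyl and aryl–oxygen bonds of the arene on the ethenyl arm are cut. The homologated acid A4 would add through its carboxylate to 3-methoxybenzyne A5 at the carbon meta to the methoxy group, and the aryl anion would take the acyl group, giving hydroxyaryl ketone A6.
- Merits: free of transition metals; the phenol and the side chain are installed on adjacent carbons in one operation with regiochemistry set by the methoxy group. The phenol arrives unprotected, which is more economical for that arene than the protection and deprotection of the chosen route.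
- Weak points: no ring and no stereocentre is formed. A4 needs one more carbon than aldehyde 6 and so an extra homologation. The ketone must be reduced and dehydrated to the E-alkene next to a quaternary carbon, where acid threatens addition of the free phenol to the ring alkene or rearrangement. A hindered aliphatic carboxylate may give aryl ester instead of insertion.
- Comparison: the coupling of 7 with 11 forms the same arene–side-chain connection directly at the alkene oxidation level with the geometry already fixed. The protecting group of the chosen route also serves as the directing group for the metalation.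

Alternative 3: Three bonds of the ring-bound benzene are cut. Irradiation of 1-diazobut-3-en-2-one A7 would give a vinylketene that adds to siloxyalkyne A8. Cyclobutenone opening and six-electron closure would then give phenol A9.
- Merits: the di-ortho-oxygenated arene is grown on the ring carbon, so no hindered coupling is needed there. The two oxygens emerge differentiated (free hydroxyl and silyl ether), which is a real advantage.
- Weak points: A8 must already hold both stereocentres, and its siloxyalkyne has to be made by strongly basic ester homologation at an allylic, epimerisable carbon. The ketene may be intercepted by the ring alkene or the second alkyne. Only one arene is addressed, and the other would need alkyne arylation followed by E-selective semi-reduction.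
- Comparison: in the chosen plan the same aryl–ring bond is never formed, because it comes with diene 4. The oxygen differentiation is already present in starting materials 1 and 8. Alternative 3 would be at least as good at the hindered carbon but much longer overall.

Key step: step 9

**Remarks on the chemistry**

- 2-Hydroxy-6-methoxybenzaldehyde 1 and diethyl (2-methylprop-2-en-1-yl)phosphonate 3 are assumed to be commercially available.
- The (S)-configured oxazaborolidinium of step 3 is taken to expose the Re face of the α-carbon of bound methacrolein. This follows from the formyl C–H···O organised complex, in which the phenyl group cis to the aldehyde covers the other face. If the sense proved opposite, the (R)-catalyst would be used with no other change.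
- The descriptors change from (1S,2S) in 6 to (1R,6S) in 7 and (1R,2R) from 12 onwards only because the substituent priorities and the ring numbering change; no centre is touched.
- In the twofold steps 7 to 10 the two arenes react independently. Half-converted species are not numbered, and each intermediate is drawn with both arenes at the same stage.

## Route

Step 1
Reactants: 1 2-hydroxy-6-methoxybenzaldehyde
Product: 2 2-methoxy-6-(methoxymethoxy)benzaldehyde
Conditions: NaH, MOMCl, DMF, 0 °C → rt
Reagents that add atoms: chloromethyl methyl ether, COCCl
Why: Williamson-type O-alkylation of the sodium phenoxide with an α-chloro ether; the aldehyde has no α-hydrogen, so hydride only deprotonates the chelated phenol, and the acetal formed withstands the basic and organometallic steps that follow.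

Step 2
Reactants: 2 2-methoxy-6-(methoxymethoxy)benzaldehyde; 3 diethyl (2-methylprop-2-en-1-yl)phosphonate
Product: 4 1-methoxy-3-(methoxymethoxy)-2-[(1E)-3-methylbuta-1,3-dien-1-yl]benzene
Conditions: 3, n-BuLi, THF, −78 °C; DMPU; then 2, −78 °C → rt
Reagents that add atoms: none
Why: Horner–Wadsworth–Emmons olefination with an allylic phosphonate: α-attack of the lithiated phosphonate (favoured by the polar co-solvent) and elimination of lithium diethyl phosphate should give the (E)-diene, the geometry that can reach the s-cis conformation needed in step 3.

Step 3
Reactants: 4 1-methoxy-3-(methoxymethoxy)-2-[(1E)-3-methylbuta-1,3-dien-1-yl]benzene; 5 methacrolein (2-methylprop-2-enal)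
Product: 6 (1S,2S)-2-[2-methoxy-6-(methoxymethoxy)phenyl]-1,4-dimethylcyclohex-3-ene-1-carbaldehyde (aryl cis to CHO)
Conditions: (S)-3,3-diphenyl-1-(2-methylphenyl)tetrahydro-1H,3H-pyrrolo[1,2-c][1,3,2]oxazaborole (20 mol%), HN(SO2CF3)2 (17 mol%), CH2Cl2, −78 → −40 °C
Reagents that add atoms: none
Why: Catalytic enantioselective Diels–Alder reaction of an α-substituted enal on a cationic oxazaborolidine: the aryl group at C1 and the methyl group at C3 of the diene both put the largest HOMO coefficient on the CH2 terminus, which bonds to the β-carbon of the activated enal, so the aryl-bearing carbon bonds to the α-carbon. The endo orientation of the formyl group places the aryl group cis to CHO (C2 set relative to C1), and the catalyst, which holds the enal by boron coordination and a formyl C–H···O contact with a phenyl group over one face, exposes the Re face of the α-carbon (C1 set as S in 6).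

Step 4
Reactants: 6 (1S,2S)-2-[2-methoxy-6-(methoxymethoxy)phenyl]-1,4-dimethylcyclohex-3-ene-1-carbaldehyde
Product: 7 2-[(1R,6S)-6-[(E)-2-iodoethenyl]-3,6-dimethylcyclohex-2-en-1-yl]-1-methoxy-3-(methoxymethoxy)benzene
Conditions: CHI3, CrCl2, THF, 0 °C → rt
Reagents that add atoms: iodoform, IC(I)I
Why: Takai iodo-olefination: the geminal dichromium species formed from CHI3 and divalent chromium adds to the aldehyde and eliminates to the (E)-iodoalkene, with the E preference highest for α-branched aldehydes; the reagent is non-basic and should leave the ring alkene, the acetal and both stereocentres untouched.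

Step 5
Reactants: 8 3-methoxyphenol
Product: 9 1-methoxy-3-(methoxymethoxy)benzene
Conditions: NaH, MOMCl, DMF, 0 °C → rt
Reagents that add atoms: chloromethyl methyl ether, COCCl
Why: Williamson-type O-alkylation of the sodium phenoxide with an α-chloro ether; the methoxymethyl ether is both the phenol protection and the directing group for the metalation of step 6.

Step 6
Reactants: 7 2-[(1R,6S)-6-[(E)-2-iodoethenyl]-3,6-dimethylcyclohex-2-en-1-yl]-1-methoxy-3-(methoxymethoxy)benzene; 9 1-methoxy-3-(methoxymethoxy)benzene
Product: 12 1-methoxy-2-[(E)-2-[(1R,2R)-2-[2-methoxy-6-(methoxymethoxy)phenyl]-1,4-dimethylcyclohex-3-en-1-yl]ethenyl]-3-(methoxymethoxy)benzene, via [2-methoxy-6-(methoxymethoxy)phenyl]lithium 10 (not isolated), via chloro[2-methoxy-6-(methoxymethoxy)phenyl]zinc 11 (not isolated)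
Conditions: 9, n-BuLi, TMEDA, THF, 0 °C; ZnCl2, 0 °C → rt; then 7, Pd2(dba)3 (2.5 mol%), SPhos (2-dicyclohexylphosphino-2′,6′-dimethoxybiphenyl, 10 mol%), THF, 55 °C
Reagents that add atoms: none
Why: Directed ortho-metalation followed by Negishi coupling: C2 of 9 lies between two coordinating oxygen substituents and is the kinetically most acidic ring position, so lithiation and transmetalation should give a single arylzinc. Oxidative addition of the alkenyl iodide to zerovalent palladium and reductive elimination proceed with retention of the E geometry; the biaryl dialkylphosphine ligand is chosen for the di-ortho-substituted nucleophile.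

Step 7
Reactants: 12 1-methoxy-2-[(E)-2-[(1R,2R)-2-[2-methoxy-6-(methoxymethoxy)phenyl]-1,4-dimethylcyclohex-3-en-1-yl]ethenyl]-3-(methoxymethoxy)benzene
Product: 14 2-[(E)-2-[(1R,2R)-2-(2-hydroxy-6-methoxyphenyl)-1,4-dimethylcyclohex-3-en-1-yl]ethenyl]-3-methoxyphenol, via bis(trimethylsilyl) ether 13 (not isolated)
Conditions: TMSOTf, 2,2′-bipyridyl, CH3CN, 0 °C → rt; then H2O, rt
Reagents that add atoms: none
Why: Silyl triflate with 2,2′-bipyridyl converts aromatic methoxymethyl ethers into aryl trimethylsilyl ethers under buffered aprotic conditions, and water then frees the phenols; protic acid is avoided because a free phenol next to the ring alkene could add across it.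

Step 8
Reactants: 14 2-[(E)-2-[(1R,2R)-2-(2-hydroxy-6-methoxyphenyl)-1,4-dimethylcyclohex-3-en-1-yl]ethenyl]-3-methoxyphenol; 15 propargyl bromide (3-bromoprop-1-yne)
Product: 16 1-methoxy-2-[(E)-2-[(1R,2R)-2-[2-methoxy-6-(prop-2-yn-1-yloxy)phenyl]-1,4-dimethylcyclohex-3-en-1-yl]ethenyl]-3-(prop-2-yn-1-yloxy)benzene
Conditions: 15 (2.5 equiv), K2CO3, DMF, 50 °C
Reagents that add atoms: propargyl bromide 15 (second equivalent, for the second phenol), C#CCBr
Why: Twofold Williamson etherification by SN2 displacement at the primary propargylic bromide, one equivalent of 15 per phenol; carbonate in a dipolar aprotic solvent is mild enough to leave the terminal alkynes unisomerised.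

Step 9
Reactants: 16 1-methoxy-2-[(E)-2-[(1R,2R)-2-[2-methoxy-6-(prop-2-yn-1-yloxy)phenyl]-1,4-dimethylcyclohex-3-en-1-yl]ethenyl]-3-(prop-2-yn-1-yloxy)benzene
Product: 20 7-methoxy-8-[(E)-2-[(1R,2R)-2-(7-methoxy-2H-chromen-8-yl)-1,4-dimethylcyclohex-3-en-1-yl]ethenyl]-2H-chromene, via bis(allenyl cyclohexadienone) 17 (not isolated), via bis(ortho-allenylphenol) 18 (not isolated), via bis(ortho-quinone methide) 19 (not isolated)
Conditions: PhNEt2, 205 °C, argon
Reagents that add atoms: none
Why: On each arene the aryl propargyl ether undergoes a [3,3]-sigmatropic (propargyl Claisen) shift that breaks O–CH2 and bonds the alkyne terminus to the only unsubstituted ortho carbon, the future C4a, giving allenyl cyclohexadienone 17. Enolisation restores the arene (18), and a 1,5-hydrogen shift from the phenol oxygen to the central allene carbon gives the vinyl ortho-quinone methide 19. Each pyran ring then closes by a thermal disrotatory oxa-six-electron electrocyclisation that forms the O1–C2 bond in a six-membered ring and regains aromaticity, which makes the cascade irreversible. The closest known reaction type is the thermal conversion of aryl propargyl ethers into 2H-chromenes in a high-boiling amine solvent. No stereocentre is created: the sp3 carbons of 17 vanish on enolisation, and C1 and C2 of the carbocycle carry no acidic hydrogen and are spectators under neutral conditions. The selectivity needed is regiochemical and is secured by the substrate, since on both rings the second ortho position is the substituted carbon (future C8), so only the shift to C4a can be followed by enolisation and a shift to the blocked carbon is reversible. Base and fluoride additives are left out because they divert the allenyl phenol to 2-methylbenzofurans. The one other sigmatropic path open to the skeleton, the [3,3] shift of the 1,5-diene made up of the ethenyl arm and the ring alkene, is degenerate for two identical aryl groups and, passing through the twofold-symmetric geometry of the formal diene dimerisation, should return the same enantiomer.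

Step 10
Reactants: 20 7-methoxy-8-[(E)-2-[(1R,2R)-2-(7-methoxy-2H-chromen-8-yl)-1,4-dimethylcyclohex-3-en-1-yl]ethenyl]-2H-chromene
Product: 21 7-methoxy-8-[(E)-2-[(1R,2R)-2-(7-methoxy-2-oxo-2H-chromen-8-yl)-1,4-dimethylcyclohex-3-en-1-yl]ethenyl]-2H-chromen-2-one
Conditions: C5H5NH[CrO3Cl] (pyridinium chlorochromate), Celite, CH2Cl2, 40 °C
Reagents that add atoms: pyridinium chlorochromate, [O-][Cr](=O)(=O)Cl.c1cc[nH+]cc1
Why: Allylic oxidation of cyclic allyl ethers to α,β-unsaturated lactones with hexavalent chromium: the C2 hydrogens of each 2H-chromene are allylic and α to oxygen and their loss leads towards an aromatic benzopyrylium-type intermediate, so they should react far faster than the allylic positions of the carbocycle. Oxidation at both C2 atoms gives the two coumarin lactones of 21.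

## Compound list

1 | 2-hydroxy-6-methoxybenzaldehyde | COc1cccc(O)c1C=O | starting material
2 | 2-methoxy-6-(methoxymethoxy)benzaldehyde | O=Cc1c(OC)cccc1OCOC | intermediate
3 | diethyl (2-methylprop-2-en-1-yl)phosphonate | CCOP(=O)(CC(C)=C)OCC | starting material
4 | 1-methoxy-3-(methoxymethoxy)-2-[(1E)-3-methylbuta-1,3-dien-1-yl]benzene | COCOc1cccc(OC)c1/C=C/C(C)=C | intermediate
5 | methacrolein (2-methylprop-2-enal) | CC(=C)C=O | starting material
6 | (1S,2S)-2-[2-methoxy-6-(methoxymethoxy)phenyl]-1,4-dimethylcyclohex-3-ene-1-carbaldehyde | O=C[C@@]1(C)CCC(C)=C[C@H]1c1c(OC)cccc1OCOC | intermediate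
7 | 2-[(1R,6S)-6-[(E)-2-iodoethenyl]-3,6-dimethylcyclohex-2-en-1-yl]-1-methoxy-3-(methoxymethoxy)benzene | I/C=C/[C@@]1(C)CCC(C)=C[C@H]1c1c(OC)cccc1OCOC | intermediate
8 | 3-methoxyphenol | COc1cccc(O)c1 | starting material
9 | 1-methoxy-3-(methoxymethoxy)benzene | COCOc1cccc(OC)c1 | intermediate
10 | [2-methoxy-6-(methoxymethoxy)phenyl]lithium | [Li]c1c(OC)cccc1OCOC | intermediate (not isolated)
11 | chloro[2-methoxy-6-(methoxymethoxy)phenyl]zinc | Cl[Zn]c1c(OC)cccc1OCOC | intermediate (not isolated)
12 | 1-methoxy-2-[(E)-2-[(1R,2R)-2-[2-methoxy-6-(methoxymethoxy)phenyl]-1,4-dimethylcyclohex-3-en-1-yl]ethenyl]-3-(methoxymethoxy)benzene | COCOc1cccc(OC)c1/C=C/[C@@]1(C)CCC(C)=C[C@H]1c1c(OC)cccc1OCOC | intermediate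
13 | bis(trimethylsilyl) ether of 14: trimethyl{3-methoxy-2-[(E)-2-[(1R,2R)-2-[2-methoxy-6-(trimethylsilyloxy)phenyl]-1,4-dimethylcyclohex-3-en-1-yl]ethenyl]phenoxy}silane | COc1cccc(O[Si](C)(C)C)c1/C=C/[C@@]1(C)CCC(C)=C[C@H]1c1c(OC)cccc1O[Si](C)(C)C | intermediate (not isolated)
14 | 2-[(E)-2-[(1R,2R)-2-(2-hydroxy-6-methoxyphenyl)-1,4-dimethylcyclohex-3-en-1-yl]ethenyl]-3-methoxyphenol | COc1cccc(O)c1/C=C/[C@@]1(C)CCC(C)=C[C@H]1c1c(OC)cccc1O | intermediate
15 | propargyl bromide (3-bromoprop-1-yne) | C#CCBr | starting material
16 | 1-methoxy-2-[(E)-2-[(1R,2R)-2-[2-methoxy-6-(prop-2-yn-1-yloxy)phenyl]-1,4-dimethylcyclohex-3-en-1-yl]ethenyl]-3-(prop-2-yn-1-yloxy)benzene | COc1cccc(OCC#C)c1/C=C/[C@@]1(C)CCC(C)=C[C@H]1c1c(OC)cccc1OCC#C | intermediate (key-step precursor)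
17 | twofold ortho-Claisen product of 16: each arene present as a 3-methoxy-6-(propa-1,2-dien-1-yl)cyclohexa-2,4-dien-1-one substituted at C2, one by the (E)-ethenyl arm and one by C2 of the (1R,2R)-1,4-dimethylcyclohex-3-ene; the two dienone C6 centres are not defined | COC1=C(/C=C/[C@@]2(C)CCC(C)=C[C@H]2C2=C(OC)C=CC(C=C=C)C2=O)C(=O)C(C=C=C)C=C1 | intermediate (not isolated)
18 | 2-[(E)-2-[(1R,2R)-2-[2-hydroxy-6-methoxy-3-(propa-1,2-dien-1-yl)phenyl]-1,4-dimethylcyclohex-3-en-1-yl]ethenyl]-3-methoxy-6-(propa-1,2-dien-1-yl)phenol | COc1ccc(C=C=C)c(O)c1/C=C/[C@@]1(C)CCC(C)=C[C@H]1c1c(OC)ccc(C=C=C)c1O | intermediate (not isolated)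
19 | twofold ortho-quinone methide: each arene present as a 3-methoxy-6-(prop-2-en-1-ylidene)cyclohexa-2,4-dien-1-one substituted at C2 as in 17, (1R,2R) carbocycle | COC1=C(/C=C/[C@@]2(C)CCC(C)=C[C@H]2C2=C(OC)C=CC(=CC=C)C2=O)C(=O)C(=CC=C)C=C1 | intermediate (not isolated)
20 | 7-methoxy-8-[(E)-2-[(1R,2R)-2-(7-methoxy-2H-chromen-8-yl)-1,4-dimethylcyclohex-3-en-1-yl]ethenyl]-2H-chromene | COc1ccc2C=CCOc2c1/C=C/[C@@]1(C)CCC(C)=C[C@H]1c1c(OC)ccc2C=CCOc12 | intermediate (key-step product)
21 | 7-methoxy-8-[(E)-2-[(1R,2R)-2-(7-methoxy-2-oxo-2H-chromen-8-yl)-1,4-dimethylcyclohex-3-en-1-yl]ethenyl]-2H-chromen-2-one | COc1ccc2ccc(=O)oc2c1/C=C/[C@@]1(C)CCC(C)=C[C@H]1c1c(OC)ccc2ccc(=O)oc12 | target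

## Step count and least certain steps

Total: 10 steps. Longest linear sequence: 9 steps, from 1 through 2, 4, 6, 7, 12, 14, 16 and 20 to 21 (steps 1 to 4 and 6 to 10). Step 5 (8 to 9) is a one-step branch that joins at step 6.

**Step 9 (key step).** The most likely failure is diversion of the allenyl dienone on one ring. A [3,3] shift to the substituted ortho carbon can be followed by intramolecular cycloaddition of the allene onto the dienone. The styrene may also polymerise at 205 °C before the second ring has closed. The fallback replaces the pericyclic cascade by π-acid catalysis. It sets out from 16 and comes back at 20. Ph3PAuNTf2 (a cationic complex of monovalent gold) in CH2Cl2 at room temperature activates each alkyne for 6-endo hydroarylation by the ring carbon para to the methoxy group. This forms C4–C4a directly and leaves O1–C2 in place. It passes through no new isolable compound (entry F0).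

**Step 3.** Two failures are likely: poor endo or facial selectivity with the α-methyl enal, or acid-induced oligomerisation of the electron-rich aryl diene before cycloaddition. The fallback replaces catalyst control by resolution. It sets out from 4 and 5 and comes back at 6.
- Uncatalysed cycloaddition in toluene at 100 °C with a radical inhibitor should give, after separation from any exo isomer, rac-(1S,2S)-2-[2-methoxy-6-(methoxymethoxy)phenyl]-1,4-dimethylcyclohex-3-ene-1-carbaldehyde F1.
- Condensation with (1S,2S)-N,N′-dimethyl-1,2-diphenylethane-1,2-diamine over molecular sieves gives two diastereomeric aminals, separable by chromatography. The wanted one is (4S,5S)-2-[(1S,2R)-2-[2-methoxy-6-(methoxymethoxy)phenyl]-1,4-dimethylcyclohex-3-en-1-yl]-1,3-dimethyl-4,5-diphenylimidazolidine F2.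
- Brief two-phase hydrolysis with dilute aqueous acid returns 6.

**Step 10.** The most likely failure is loss of chemoselectivity: competing allylic oxidation of the carbocycle, attack on the electron-rich styrene, or stalling after one lactone. The fallback does not oxidise a chromene at all. It sets out from 14 and comes back at 21.
- Magnesium-mediated ortho-formylation (MgCl2, Et3N, paraformaldehyde, CH3CN, reflux) at the single free ortho position of each phenol should give 3-[(E)-2-[(1R,2R)-2-(3-formyl-2-hydroxy-6-methoxyphenyl)-1,4-dimethylcyclohex-3-en-1-yl]ethenyl]-2-hydroxy-4-methoxybenzaldehyde F3.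
- Wittig reaction with Ph3P=CHCO2Et in PhNEt2 at reflux gives the twofold ethyl (E)-2-hydroxycinnamate F4 (each formyl group of F3 replaced by an (E)-2-ethoxycarbonylethenyl group; not isolated).
- F4 isomerises and lactonises in the same pot to 21.

**Step 4.** The most likely failure is slow addition of the bulky dichromium reagent to the α-quaternary aldehyde, giving incomplete conversion or reduced E selectivity. The fallback replaces one-carbon iodo-olefination by homologation to an alkyne and hydrometalation. It sets out from 6 and comes back at 7.
- Seyferth–Gilbert homologation with dimethyl (1-diazo-2-oxopropyl)phosphonate (K2CO3, MeOH) should give 2-[(1R,6S)-6-ethynyl-3,6-dimethylcyclohex-2-en-1-yl]-1-methoxy-3-(methoxymethoxy)benzene F5.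
- Hydrozirconation with Cp2Zr(H)Cl and iodinolysis with I2 gives 7 with the E geometry fixed by syn addition.

**Step 2.** The most likely failure is competing γ-attack of the allylic phosphonate anion or incomplete elimination, giving E/Z mixtures or hydroxy phosphonates. The fallback builds the diene in two carbonyl steps. It sets out from 2 and comes back at 4.
- Aldol condensation with acetone (aqueous NaOH) should give (E)-4-[2-methoxy-6-(methoxymethoxy)phenyl]but-3-en-2-one F6.
- Wittig methylenation with Ph3P=CH2 in THF gives 4.

## Further compounds

F0 | step 9 | none | none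
F1 | step 3 | rac-(1S,2S)-2-[2-methoxy-6-(methoxymethoxy)phenyl]-1,4-dimethylcyclohex-3-ene-1-carbaldehyde (racemate, one enantiomer drawn) | O=C[C@@]1(C)CCC(C)=C[C@H]1c1c(OC)cccc1OCOC
F2 | step 3 | (4S,5S)-2-[(1S,2R)-2-[2-methoxy-6-(methoxymethoxy)phenyl]-1,4-dimethylcyclohex-3-en-1-yl]-1,3-dimethyl-4,5-diphenylimidazolidine | CN1[C@@H](c2ccccc2)[C@H](c2ccccc2)N(C)C1[C@@]1(C)CCC(C)=C[C@H]1c1c(OC)cccc1OCOC
F3 | step 10 | 3-[(E)-2-[(1R,2R)-2-(3-formyl-2-hydroxy-6-methoxyphenyl)-1,4-dimethylcyclohex-3-en-1-yl]ethenyl]-2-hydroxy-4-methoxybenzaldehyde | COc1ccc(C=O)c(O)c1/C=C/[C@@]1(C)CCC(C)=C[C@H]1c1c(OC)ccc(C=O)c1O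
F4 | step 10 | twofold ethyl (E)-2-hydroxycinnamate from F3 (each formyl group of F3 replaced by an (E)-2-ethoxycarbonylethenyl group) | CCOC(=O)/C=C/c1ccc(OC)c(/C=C/[C@@]2(C)CCC(C)=C[C@H]2c2c(OC)ccc(/C=C/C(=O)OCC)c2O)c1O
F5 | step 4 | 2-[(1R,6S)-6-ethynyl-3,6-dimethylcyclohex-2-en-1-yl]-1-methoxy-3-(methoxymethoxy)benzene | C#C[C@@]1(C)CCC(C)=C[C@H]1c1c(OC)cccc1OCOC
F6 | step 2 | (E)-4-[2-methoxy-6-(methoxymethoxy)phenyl]but-3-en-2-one | CC(=O)/C=C/c1c(OC)cccc1OCOC
A1 | alternative 1 | methyl 5-methoxy-2-oxo-2H-chromene-3-carboxylate | COC(=O)c1cc2c(OC)cccc2oc1=O
A2 | alternative 1 | (E)-trimethyl(2-methylbuta-1,3-dien-1-yl)silane | C[Si](C)(C)/C=C(C)/C=C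
A3 | alternative 1 | cis-fused methyl 1-methoxy-9-methyl-6-oxo-10-(trimethylsilyl)-7,10-dihydro-6H-benzo[c]chromene-6a(10aH)-carboxylate (silyl-bearing centre undefined) | COc1cccc2OC(=O)[C@@]3(C(=O)OC)CC=C(C)C([Si](C)(C)C)[C@H]3c12
A4 | alternative 2 | 2-{(1R,2R)-2-[2-methoxy-6-(methoxymethoxy)phenyl]-1,4-dimethylcyclohex-3-en-1-yl}acetic acid | OC(=O)C[C@@]1(C)CCC(C)=C[C@H]1c1c(OC)cccc1OCOC
A5 | alternative 2 | 3-methoxybenzyne (3-methoxy-1,2-didehydrobenzene) | COC1=CC=CC#C1
A6 | alternative 2 | 1-(2-hydroxy-6-methoxyphenyl)-2-{(1R,2R)-2-[2-methoxy-6-(methoxymethoxy)phenyl]-1,4-dimethylcyclohex-3-en-1-yl}ethan-1-one | COc1cccc(O)c1C(=O)C[C@@]1(C)CCC(C)=C[C@H]1c1c(OC)cccc1OCOC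
A7 | alternative 3 | 1-diazobut-3-en-2-one | C=CC(=O)C=[N+]=[N-]
A8 | alternative 3 | triisopropyl({[(1R,6S)-3,6-dimethyl-6-[(triisopropylsilyl)ethynyl]cyclohex-2-en-1-yl]ethynyl}oxy)silane | CC(C)[Si](C(C)C)(C(C)C)OC#C[C@@H]1C=C(C)CC[C@]1(C)C#C[Si](C(C)C)(C(C)C)C(C)C
A9 | alternative 3 | 2-[(1R,6S)-3,6-dimethyl-6-[(triisopropylsilyl)ethynyl]cyclohex-2-en-1-yl]-3-[(triisopropylsilyl)oxy]phenol | Oc1cccc(O[Si](C(C)C)(C(C)C)C(C)C)c1[C@@H]1C=C(C)CC[C@]1(C)C#C[Si](C(C)C)(C(C)C)C(C)C
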